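**Plan**

- Retrosynthesis (locants of the C32 main chain; C14 is the quaternary oxirane carbon, C15 the oxirane CH): cut O–C15 (invertive closure of a 14,15-diol 15-mesylate), then one C–H of the C14 methyl (hydride opening of a terminal oxirane), then both C–O bonds of that oxirane (epoxidation of C14=CH2), then C14–C15 (alkenyl–aldehyde coupling), then C16–C17 (acetate alkylation).
- Enabling feature: the methyl on the quaternary oxirane carbon C14 is a masked exocyclic CH2. Unmasked, C14 is the inner carbon of a 1,1-disubstituted alkene directly beside a secondary carbinol at C15, the future oxirane CH, and that carbinol can steer an oxidant onto C14=CH2.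
- Forward: natural phytol gives a C22 aldehyde (7) and, by ozonolysis, a C18 2-iodoalkene (13). They are joined at C14–C15, the directed epoxidation makes a terminal oxirane (the only ring formed before the end), hydride opens it, and the target's oxirane is closed last.
- Stereochemistry: C6, C10, C23 and C27 come unchanged from phytol. C15 is set by a chiral chromium catalyst, C14 by the C15 carbinol in the vanadium epoxidation (erythro), and C15 is inverted in the final closure to give the (14S,15R) oxirane with the two long chains cis.

Key step: step 9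

Assumption: the oxazoline–sulfonamide ligand of step 8 is written as its (R)-antipode; whichever antipode gives the (S)-carbinol in a test coupling (MTPA ester analysis) is the one used.

**Route**

Step 1
Reactants: 1 (2E,7R,11R)-phytol
Product: 2 (2E,7R,11R)-1-bromo-3,7,11,15-tetramethylhexadec-2-ene (phytyl bromide)
Conditions: PBr3 (0.4 equiv), Et2O, −10 → 0 °C; used without storage
Reagents that add atoms: phosphorus tribromide, BrP(Br)Br
Why: SN2 bromination of a primary allylic alcohol through its phosphite ester, the usual way to phytyl bromide, should keep the E alkene and leave both stereocentres untouched.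

Step 2
Reactants: 2 phytyl bromide; 3 tert-butyl acetate
Product: 5 tert-butyl (4E,9R,13R)-5,9,13,17-tetramethyloctadec-4-enoate, via lithium enolate of tert-butyl acetate 4 (not isolated)
Conditions: 3 (2.3 equiv), LiN(i-Pr)2 (2.2 equiv), THF, −78 °C; then 2, −78 → 0 °C
Reagents that add atoms: tert-butyl acetate (3), CC(=O)OC(C)(C)C
Why: lithium ester enolate alkylation (SN2 at the primary allylic carbon), with the enolate in excess to suppress double alkylation; no stereocentre is formed and the alkene geometry is not involved.

Step 3
Reactants: 5 C22 tert-butyl ester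
Product: 6 (4E,9R,13R)-5,9,13,17-tetramethyloctadec-4-en-1-ol
Conditions: LiAlH4, THF, 0 °C → rt; NaOH/H2O work-up
Reagents that add atoms: none
Why: hydride reduction of an ester to the primary alcohol; the isolated trisubstituted alkene is inert to LiAlH4.

Step 4
Reactants: 6 C22 alcohol
Product: 7 (4E,9R,13R)-5,9,13,17-tetramethyloctadec-4-enal
Conditions: PhI(OAc)2 (1.1 equiv), TEMPO (10 mol%), CH2Cl2, rt
Reagents that add atoms: none
Why: nitroxyl-catalysed (TEMPO/PhI(OAc)2) oxidation of a primary alcohol stops at the aldehyde, does not touch the alkene, and there is no α-stereocentre to lose.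

Step 5
Reactants: 1 (2E,7R,11R)-phytol
Product: 8 (6R,10R)-6,10,14-trimethylpentadecan-2-one (phytone)
Conditions: O3, CH2Cl2/MeOH, −78 °C; then Me2S, −78 °C → rt
Reagents that add atoms: ozone, [O-][O+]=O
Why: ozonolysis with reductive work-up cleaves the only C=C bond to the methyl ketone; the stereocentres lie far from the carbonyl and cannot epimerise.

Step 6
Reactants: 8 phytone
Product: 11 (6R,10R)-6,10,14-trimethylpentadec-1-yne, via kinetic lithium enolate 9 (not isolated), via enol diethyl phosphate 10 (not isolated)
Conditions: LiN(i-Pr)2 (1.05 equiv), THF, −78 °C; ClP(O)(OEt)2, −78 °C → rt; then LiN(i-Pr)2 (2.3 equiv), −78 °C → rt; aq. NH4Cl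
Reagents that add atoms: none
Why: methyl ketone to terminal alkyne by kinetic enolisation at the methyl group, O-phosphorylation and base-induced E2 elimination of diethyl phosphate from the terminal enol phosphate, a sequence established for terpenoid methyl ketones.

Step 7
Reactants: 11 C18 terminal alkyne
Product: 13 (6R,10R)-2-iodo-6,10,14-trimethylpentadec-1-ene, via (Z)-2-iodoalkenylborane 12 (not isolated)
Conditions: B-iodo-9-borabicyclo[3.3.1]nonane (1.2 equiv), pentane, −20 → 0 °C; then AcOH, 0 °C → rt
Reagents that add atoms: B-iodo-9-borabicyclo[3.3.1]nonane, IB1C2CCCC1CCC2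
Why: syn-iodoboration of a terminal alkyne places boron on C1 and iodine on C2 (Markovnikov haloboration) and acetic acid then protodeboronates the alkenylborane, the standard route to 2-iodo-1-alkenes.

Step 8
Reactants: 7 C22 aldehyde; 13 C18 2-iodoalkene
Product: 14 (6R,10R,15S,18E,23R,27R)-2,6,10,19,23,27,31-heptamethyl-14-methylidenedotriacont-18-en-15-ol
Conditions: CrCl2 (10 mol%), (R)-N-[2-(4-isopropyl-4,5-dihydrooxazol-2-yl)-6-methylphenyl]methanesulfonamide (11 mol%), 1,8-bis(dimethylamino)naphthalene (11 mol%), NiCl2(2,9-dimethyl-1,10-phenanthroline) (2 mol%), Mn (2 equiv), Zr(C5H5)2Cl2 (1.1 equiv), LiCl (2 equiv), MeCN/DME, rt; aq. work-up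
Reagents that add atoms: none
Why: catalytic asymmetric Nozaki–Hiyama–Kishi coupling, in which zerovalent nickel inserts into the C–I bond, the alkenyl group passes to trivalent chromium carrying the sulfonamide ligand and adds to one face of the aldehyde to set C15 as S, while Mn returns chromium to the divalent state and Zr(C5H5)2Cl2 frees it from the product alkoxide.

Step 9
Reactants: 14 (S)-C40 2-methylene allylic alcohol; 15 tert-butyl hydroperoxide
Product: 16 (1S,4E,9R,13R)-5,9,13,17-tetramethyl-1-{(2R)-2-[(4R,8R)-4,8,12-trimethyltridecyl]oxiran-2-yl}octadec-4-en-1-ol (erythro epoxy alcohol)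
Conditions: VO(acac)2 (3 mol%), tert-butyl hydroperoxide (1.1 equiv, in decane), toluene, 0 °C; then aq. Na2S2O3
Reagents that add atoms: tert-butyl hydroperoxide (15), CC(C)(C)OO
Why: The hydroperoxide oxidises the tetravalent vanadium of VO(acac)2 to a pentavalent vanadate, which takes up the C15 alkoxide of 14 and a tert-butylperoxide ligand and then passes the metal-bound peroxide oxygen to the neighbouring C14=CH2 bond inside the complex. This is the hydroxyl-directed vanadium epoxidation of an acyclic secondary allylic alcohol that carries a substituent on the inner alkene carbon, the substrate class for which the reagent is most erythro-selective. The single ring, the oxirane, is closed by concerted transfer of one oxygen atom to both alkene carbons (C14–O and CH2–O form together), not by a ring-closing substitution. The new C14 centre is controlled by the (S)-C15 carbinol: the small O–C15–C14=CH2 dihedral angle demanded by the metal leaves two rotamers, and the one that puts the C15 side chain beside the C16 chain on C14 suffers allylic 1,2-strain, so oxygen should arrive on the face that gives (R)-C14, the erythro product. Chemoselectivity is also needed, because the C18=C19 alkene is bishomoallylic to the same hydroxyl and could be epoxidised with direction as well; that process is much slower than the allylic one, so a slight excess of oxidant at 0 °C and a prompt reductive quench should leave it intact. The carbinol carbon itself is not touched, so the enantiomeric purity set in step 8 is carried through.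

Step 10
Reactants: 16 erythro epoxy alcohol
Product: 17 (6R,10R,14S,15S,18E,23R,27R)-2,6,10,14,19,23,27,31-octamethyldotriacont-18-ene-14,15-diol
Conditions: LiAlH4 (2 equiv), THF, 0 °C → rt; NaOH/H2O work-up
Reagents that add atoms: none
Why: SN2 hydride opening of the oxirane at its unsubstituted CH2 carbon (the quaternary C14 is blocked) turns CH2 into the C14 methyl and leaves the C14–O bond, and so the C14 configuration, untouched.

Step 11
Reactants: 17 (14S,15S)-diol
Product: 19 (2S,3R)-2-methyl-3-[(3E,8R,12R)-4,8,12,16-tetramethylheptadec-3-en-1-yl]-2-[(4R,8R)-4,8,12-trimethyltridecyl]oxirane (CNP0229802.1), via secondary mesylate 18 (not isolated)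
Conditions: MsCl (1.2 equiv), pyridine, CH2Cl2, 0 °C; then K2CO3, MeOH, rt
Reagents that add atoms: none
Why: the secondary C15 hydroxyl is sulfonylated selectively (the tertiary one is too hindered) and the C14 alkoxide then displaces the mesylate from the back in an intramolecular Williamson substitution (3-exo-tet), inverting C15 to R and giving the cis-type oxirane.

**Compound list**

1 | (2E,7R,11R)-phytol | C/C(=C\CO)CCC[C@H](C)CCC[C@H](C)CCCC(C)C | starting material
2 | (2E,7R,11R)-1-bromo-3,7,11,15-tetramethylhexadec-2-ene | C/C(=C\CBr)CCC[C@H](C)CCC[C@H](C)CCCC(C)C | intermediate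
3 | tert-butyl acetate | CC(=O)OC(C)(C)C | starting material
4 | lithium enolate of tert-butyl acetate | C=C([O-])OC(C)(C)C.[Li+] | intermediate (not isolated)
5 | tert-butyl (4E,9R,13R)-5,9,13,17-tetramethyloctadec-4-enoate | C/C(=C\CCC(=O)OC(C)(C)C)CCC[C@H](C)CCC[C@H](C)CCCC(C)C | intermediate
6 | (4E,9R,13R)-5,9,13,17-tetramethyloctadec-4-en-1-ol | C/C(=C\CCCO)CCC[C@H](C)CCC[C@H](C)CCCC(C)C | intermediate
7 | (4E,9R,13R)-5,9,13,17-tetramethyloctadec-4-enal | C/C(=C\CCC=O)CCC[C@H](C)CCC[C@H](C)CCCC(C)C | intermediate
8 | (6R,10R)-6,10,14-trimethylpentadecan-2-one | CC(=O)CCC[C@H](C)CCC[C@H](C)CCCC(C)C | intermediate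
9 | lithium (6R,10R)-6,10,14-trimethylpentadec-1-en-2-olate | C=C([O-])CCC[C@H](C)CCC[C@H](C)CCCC(C)C.[Li+] | intermediate (not isolated)
10 | diethyl (6R,10R)-6,10,14-trimethylpentadec-1-en-2-yl phosphate | C=C(OP(=O)(OCC)OCC)CCC[C@H](C)CCC[C@H](C)CCCC(C)C | intermediate (not isolated)
11 | (6R,10R)-6,10,14-trimethylpentadec-1-yne | C#CCCC[C@H](C)CCC[C@H](C)CCCC(C)C | intermediate
12 | 9-[(1Z,6R,10R)-2-iodo-6,10,14-trimethylpentadec-1-en-1-yl]-9-borabicyclo[3.3.1]nonane | I/C(=C\B1C2CCCC1CCC2)CCC[C@H](C)CCC[C@H](C)CCCC(C)C | intermediate (not isolated)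
13 | (6R,10R)-2-iodo-6,10,14-trimethylpentadec-1-ene | C=C(I)CCC[C@H](C)CCC[C@H](C)CCCC(C)C | intermediate
14 | (6R,10R,15S,18E,23R,27R)-2,6,10,19,23,27,31-heptamethyl-14-methylidenedotriacont-18-en-15-ol | C/C(=C\CC[C@H](O)C(=C)CCC[C@H](C)CCC[C@H](C)CCCC(C)C)CCC[C@H](C)CCC[C@H](C)CCCC(C)C | intermediate
15 | tert-butyl hydroperoxide | CC(C)(C)OO | starting material
16 | (1S,4E,9R,13R)-5,9,13,17-tetramethyl-1-{(2R)-2-[(4R,8R)-4,8,12-trimethyltridecyl]oxiran-2-yl}octadec-4-en-1-ol | C/C(=C\CC[C@H](O)[C@@]1(OC1)CCC[C@H](C)CCC[C@H](C)CCCC(C)C)CCC[C@H](C)CCC[C@H](C)CCCC(C)C | intermediate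
17 | (6R,10R,14S,15S,18E,23R,27R)-2,6,10,14,19,23,27,31-octamethyldotriacont-18-ene-14,15-diol | C/C(=C\CC[C@H](O)[C@@](C)(O)CCC[C@H](C)CCC[C@H](C)CCCC(C)C)CCC[C@H](C)CCC[C@H](C)CCCC(C)C | intermediate
18 | (6R,10R,14S,15S,18E,23R,27R)-14-hydroxy-2,6,10,14,19,23,27,31-octamethyldotriacont-18-en-15-yl methanesulfonate | C/C(=C\CC[C@H](OS(C)(=O)=O)[C@@](C)(O)CCC[C@H](C)CCC[C@H](C)CCCC(C)C)CCC[C@H](C)CCC[C@H](C)CCCC(C)C | intermediate (not isolated)
19 | (2S,3R)-2-methyl-3-[(3E,8R,12R)-4,8,12,16-tetramethylheptadec-3-en-1-yl]-2-[(4R,8R)-4,8,12-trimethyltridecyl]oxirane | C/C(=C\CC[C@H]1O[C@@]1(C)CCC[C@H](C)CCC[C@H](C)CCCC(C)C)CCC[C@H](C)CCC[C@H](C)CCCC(C)C | target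

**Step count**

Total: 11 steps. Longest linear sequence: 8 steps (steps 1–4, then 8–11); the C18 branch (steps 5–7) joins at step 8.

**Steps most likely to fail, with fallbacks**

Step 8. The risk is insufficient facial discrimination at the unbranched aldehyde (or the wrong sense with the chosen ligand antipode), together with slow turnover of two very lipophilic partners in a polar medium. The fallback sets out from 7 and 13 and gives up catalyst control in the C–C bond formation. A stoichiometric achiral Ni/Cr coupling (CrCl2 in excess, NiCl2 catalytic, DMF/THF) would give the C15-epimeric (6R,10R,15RS,18E,23R,27R)-2,6,10,19,23,27,31-heptamethyl-14-methylidenedotriacont-18-en-15-ol F1. Dess–Martin periodinane would oxidise it to the α-methylene ketone (6R,10R,18E,23R,27R)-2,6,10,19,23,27,31-heptamethyl-14-methylidenedotriacont-18-en-15-one F2. A Corey–Bakshi–Shibata reduction with the (R)-2-methyl oxazaborolidine and catecholborane (toluene, −78 °C), in which the 1-alkylvinyl group acts as the large substituent, should then deliver the (S)-carbinol. The fallback rejoins the route at 14.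

Step 9. The risks are erosion of facial selectivity at C14=CH2, competing hydroxyl-directed oxidation of the bishomoallylic C18=C19 alkene, and over-oxidation once the allylic alkene is consumed. The fallback sets out from 14 and replaces substrate direction by reagent control: a Katsuki–Sharpless epoxidation with Ti(O-i-Pr)4, L-(+)-diisopropyl tartrate and tert-butyl hydroperoxide (4 Å molecular sieves, CH2Cl2, −20 °C). With L-(+)-tartrate the (S)-alcohol is the fast-reacting, matched enantiomer and should give the same erythro epoxy alcohol. The titanium tartrate catalyst does not epoxidise isolated or bishomoallylic alkenes under these conditions, and kinetic resolution would remove residual (R)-carbinol. The fallback rejoins the route at 16 and makes no compound outside the list (F0).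

Step 6. The risk is incomplete regiocontrol in the enolisation, which would lead through the internal enol phosphate to allene and internal-alkyne contaminants that are hard to separate from the terminal alkyne, and base-induced alkyne–allene isomerisation. The fallback sets out from 8 and avoids the alkyne altogether. Condensation with 2,4,6-triisopropylbenzenesulfonylhydrazide (THF, catalytic HCl, rt) would give the (E)-2,4,6-triisopropylbenzenesulfonylhydrazone of phytone F3. A Shapiro reaction (s-BuLi, 2.2 equiv, TMEDA/hexane, −78 → 0 °C) deprotonates at the methyl group and loses sulfinate and nitrogen to give (6R,10R)-2-lithio-6,10,14-trimethylpentadec-1-ene F4, which is quenched with I2 at −78 °C. The fallback rejoins the route at 13, so steps 6 and 7 are both replaced.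

**Further compounds**

F1 | step 8 | (6R,10R,15RS,18E,23R,27R)-2,6,10,19,23,27,31-heptamethyl-14-methylidenedotriacont-18-en-15-ol (C15 epimer mixture) | C/C(=C\CCC(O)C(=C)CCC[C@H](C)CCC[C@H](C)CCCC(C)C)CCC[C@H](C)CCC[C@H](C)CCCC(C)C
F2 | step 8 | (6R,10R,18E,23R,27R)-2,6,10,19,23,27,31-heptamethyl-14-methylidenedotriacont-18-en-15-one | C/C(=C\CCC(=O)C(=C)CCC[C@H](C)CCC[C@H](C)CCCC(C)C)CCC[C@H](C)CCC[C@H](C)CCCC(C)C
F0 | step 9 | none | none
F3 | step 6 | (E)-2,4,6-triisopropylbenzenesulfonylhydrazone of (6R,10R)-6,10,14-trimethylpentadecan-2-one | C/C(=N\NS(=O)(=O)c1c(C(C)C)cc(C(C)C)cc1C(C)C)CCC[C@H](C)CCC[C@H](C)CCCC(C)C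
F4 | step 6 | (6R,10R)-2-lithio-6,10,14-trimethylpentadec-1-ene | C=C([Li])CCC[C@H](C)CCC[C@H](C)CCCC(C)C
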